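The data are calculated with constants of no real substance, and the scatter is random.

A ratio prices this kinetic resolution. The larch run's last reading gives 23.3 for the selectivity factor, the logarithm of how far c(left-handed substrate) has fallen divided by the same logarithm for c(right-handed substrate). It is a reading, and a rough one, since the right-handed loss of 3.2 percentage points carries a scatter of 0.5 points.

in all of them: free catalyst 0.05 mol%
- larch: left-handed substrate 0.50 M; right-handed substrate 0.50 M; coupling partner 1.5 equiv; run made earlier
- alder: left-handed substrate 1 M; right-handed substrate 1 M; coupling partner 0.75 equiv; run made earlier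
- flask: left-handed substrate 1.0 M; right-handed substrate 1.0 M; coupling partner 1.50 equiv; time 25 h

| run | time / h | right-handed substrate / % | left-handed substrate / % |
|---|---|---|---|
| larch | 3.00 | 49.1 | 33.4 |
| larch | 6.00 | 48.4 | 23.7 |
| larch | 10.0 | 48.3 | 16.9 |
| larch | 12.0 | 48.2 | 14.2 |
| larch | 15.0 | 46.8 | 10.7 |
| alder | 1.33 | 48.9 | 40.1 |
| alder | 4.00 | 49.7 | 29.5 |
| alder | 8.00 | 48.4 | 22.3 |
| alder | 10.0 | 49.1 | 20.1 |
| alder | 15.0 | 47.6 | 19.0 |

(readings scatter by 0.5 percentage points)

1. whether the excess of right-handed substrate over left-handed substrate among what is left of the two reaches 95% by 25 h (yes / no)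
2. the highest excess of right-handed substrate over left-handed substrate among what is left of the two up to 25 h

- free catalyst is single-handed; left-handed substrate and right-handed substrate are mirror images of each other, charged as a racemate, each of them at the stated concentration

I treat the right-handed loss as a small correction and reckon it from the ratio. An excess of 95% needs the logarithm of c(right-handed substrate) to fall by 0.164, so the flask then keeps 42.4% of the two charged as right-handed substrate. By this reckoning both substrates together have then taken 1.13 equivalents of coupling partner, less than the 1.50 equiv charged. My reckoning prices the excess but does not time it. The forecast does time it and says no, with a top of 94.5% (range 92% to 96.5%): “This is borderline”.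

The flask answers yes, with a top of 98.1%.

    free catalyst + left-handed substrate ⇌ catalyst intermediate A (K = 2.20 M⁻¹, k = 14.0 M⁻¹ s⁻¹)
    free catalyst + right-handed substrate ⇌ catalyst intermediate B (K = 0.530 M⁻¹, k = 0.500 M⁻¹ s⁻¹)
    coupling partner + catalyst intermediate A → free catalyst + left-handed product (k = 0.230 M⁻¹ s⁻¹)
    coupling partner + catalyst intermediate B → free catalyst + right-handed product (k = 0.0360 M⁻¹ s⁻¹)
    left-handed product ⇌ right-handed product (k = 1.20 × 10⁻⁴ s⁻¹)
    coupling partner + free catalyst → spent catalyst (k = 7.70 × 10⁻⁶ M⁻¹ s⁻¹)
    coupling partner → decomposed reagent (k = 3.60 × 10⁻⁶ s⁻¹)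

The flask reaches the wanted excess at 16.9 h, with 43.3% of the two charged still right-handed substrate, beside my 42.4%. The same 23.3 turns the alder run's 19.0% of left-handed substrate at 15.0 h into 48.0% of right-handed substrate, read there as 47.6%. Of what makes the flask's excess at 25 h, the path from free catalyst + left-handed substrate to catalyst intermediate A, both ways, has the largest single effect: with it taken away, that excess is −24.0% instead of 98.1%.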